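Assumption: the target SMILES has no stereocentre and no specified axis or plane, so it is treated as achiral and no stereocontrol is needed. Compounds 2, 5 and 7 are taken as catalogue building blocks.

**Retrosynthetic overview**
1. Target 13 ⇐ macrocyclic trimethyl ether 12 by global O-demethylation.
2. 12 ⇐ seco-bis(bibenzyl) 10 by oxidative phenol C–O coupling: the ring B phenol oxygen attacks C5 of the bromoguaiacol ring A with loss of Br. This closes the 17-membered macrocycle, the only ring formed, with the same bond and polarity as the oxidative coupling of two bibenzyl units in liverworts.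
3. 10 ⇐ bis-stilbene 9 (diimide) ⇐ aldehyde 6 + ring B phosphonium salt 7 (Wittig).
4. 6 ⇐ stilbene 4 + fluoroaldehyde 5 by SNAr with ring D's own phenol oxygen as nucleophile. A phenol oxidation cannot deliver C2 of ring C selectively, because the position para to the ring C hydroxyl is free.
5. 4 ⇐ 5-bromovanillin 1 + ring D phosphonium salt 2 (Wittig). All four benzene rings are bought.

**Route**

Step 1
Reactants: 1 5-bromovanillin; 2 (2-hydroxybenzyl)triphenylphosphonium bromide
Product: 4 2-bromo-4-[2-(2-hydroxyphenyl)ethenyl]-6-methoxyphenol (E/Z mixture), via phenolate ylide 3 (not isolated)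
Conditions: KOtBu (3.3 eq), THF, 0 °C → reflux; aq. HCl work-up
Reagents that add atoms: none
Why: Wittig olefination of the semi-stabilised ylide 3 with the aldehyde tolerates both free phenols when three equivalents of base are used, and the alkene geometry is irrelevant because the double bond is reduced in step 4 (no stereocentre formed).

Step 2
Reactants: 4 2-bromo-4-[2-(2-hydroxyphenyl)ethenyl]-6-methoxyphenol; 5 2-fluoro-3,4-dimethoxybenzaldehyde
Product: 6 2-{2-[2-(3-bromo-4-hydroxy-5-methoxyphenyl)ethenyl]phenoxy}-3,4-dimethoxybenzaldehyde (E/Z mixture)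
Conditions: Cs2CO3 (3 eq), DMSO, 120 °C, Ar
Reagents that add atoms: none
Why: SNAr (addition–elimination through a Meisenheimer adduct stabilised by the ortho-formyl group) displaces fluoride, and the ring D phenoxide reacts in preference to the ring A one because it is about two pK units more basic and has one ortho substituent instead of the flanking Br and OMe.

Step 3
Reactants: 6 2-{2-[2-(3-bromo-4-hydroxy-5-methoxyphenyl)ethenyl]phenoxy}-3,4-dimethoxybenzaldehyde; 7 (4-hydroxybenzyl)triphenylphosphonium bromide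
Product: 9 2-bromo-4-{2-[2-(6-[2-(4-hydroxyphenyl)ethenyl]-2,3-dimethoxyphenoxy)phenyl]ethenyl}-6-methoxyphenol (E/Z mixture at both alkenes), via phenolate ylide 8 (not isolated)
Conditions: KOtBu (3.3 eq), THF, 0 → 50 °C; aq. HCl work-up
Reagents that add atoms: none
Why: Wittig olefination of the non-phenolic aryl aldehyde with the electron-rich phenolate ylide 8 installs ring B with its free hydroxyl and so avoids a protecting group (no stereocentre formed, geometry removed in step 4).

Step 4
Reactants: 9 2-bromo-4-{2-[2-(6-[2-(4-hydroxyphenyl)ethenyl]-2,3-dimethoxyphenoxy)phenyl]ethenyl}-6-methoxyphenol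
Product: 10 2-bromo-4-{2-[2-(6-[2-(4-hydroxyphenyl)ethyl]-2,3-dimethoxyphenoxy)phenyl]ethyl}-6-methoxyphenol
Conditions: TsNHNH2 (10 eq), NaOAc (10 eq), THF/H2O 1:1, reflux
Reagents that add atoms: none
Why: Diimide reduction transfers H2 to both stilbene double bonds and leaves the aryl bromide needed in step 5 untouched, which Pd/C hydrogenation would not (no stereocentre formed).

Step 5
Reactants: 10 2-bromo-4-{2-[2-(6-[2-(4-hydroxyphenyl)ethyl]-2,3-dimethoxyphenoxy)phenyl]ethyl}-6-methoxyphenol
Product: 12 macrocyclic bis(bibenzyl) trimethyl ether (ring A 4-hydroxy-3-methoxy-5-aryloxy; ring C 3,4-dimethoxy-2-aryloxy), via macrocyclic 4-methoxycyclohexadienone 11 (not isolated)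
Conditions: Tl(NO3)3·3H2O (1.2 eq), MeOH/THF 4:1, 1 mM, −20 → 0 °C; then Zn dust, AcOH, rt
Reagents that add atoms: none
Why: Proposed new method: two-electron oxidation of the most electron-rich ring (the 2-bromo-6-methoxyphenol, ring A) gives a phenoxonium ion that the ring B phenol oxygen attacks at the bromine-bearing ortho carbon, bromide leaves, methanol caps the para position to give dienone 11 and zinc reduces this to the diaryl ether, while adducts at the para or OMe-bearing carbons are returned to 10 by the same zinc treatment so that only the C–Br site is productive; the closest known reaction type is the Tl(III)- or anode-mediated oxidative phenol coupling of ortho-halophenols to isodityrosine-type diaryl ether macrocycles, extended here to a bromoguaiacol electrophile and an unhalogenated phenol nucleophile, and no stereocentre is created.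

Step 6
Reactants: 12 macrocyclic bis(bibenzyl) trimethyl ether
Product: 13 target tetraol CNP0114693.0
Conditions: BBr3 (8 eq), CH2Cl2, −78 °C → rt; then H2O, 0 °C
Reagents that add atoms: none
Why: BBr3 O-demethylation (Lewis-acid aryl methyl ether cleavage) removes the three methyl groups and leaves the two diaryl ethers intact, and there is no stereocentre to set or scramble.

**Compound list**
1 | 5-bromovanillin (3-bromo-4-hydroxy-5-methoxybenzaldehyde) | COc1cc(C=O)cc(Br)c1O | starting material
2 | (2-hydroxybenzyl)triphenylphosphonium bromide | [Br-].Oc1ccccc1C[P+](c1ccccc1)(c1ccccc1)c1ccccc1 | starting material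
3 | potassium 2-[(triphenylphosphoranylidene)methyl]phenolate (ylide, not isolated) | [K+].[O-]c1ccccc1C=P(c1ccccc1)(c1ccccc1)c1ccccc1 | intermediate
4 | 2-bromo-4-[2-(2-hydroxyphenyl)ethenyl]-6-methoxyphenol, E/Z mixture | COc1cc(C=Cc2ccccc2O)cc(Br)c1O | intermediate
5 | 2-fluoro-3,4-dimethoxybenzaldehyde | COc1ccc(C=O)c(F)c1OC | starting material
6 | 2-{2-[2-(3-bromo-4-hydroxy-5-methoxyphenyl)ethenyl]phenoxy}-3,4-dimethoxybenzaldehyde, E/Z mixture | COc1ccc(C=O)c(Oc2ccccc2C=Cc2cc(Br)c(O)c(OC)c2)c1OC | intermediate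
7 | (4-hydroxybenzyl)triphenylphosphonium bromide | [Br-].Oc1ccc(C[P+](c2ccccc2)(c2ccccc2)c2ccccc2)cc1 | starting material
8 | potassium 4-[(triphenylphosphoranylidene)methyl]phenolate (ylide, not isolated) | [K+].[O-]c1ccc(C=P(c2ccccc2)(c2ccccc2)c2ccccc2)cc1 | intermediate
9 | 2-bromo-4-{2-[2-(6-[2-(4-hydroxyphenyl)ethenyl]-2,3-dimethoxyphenoxy)phenyl]ethenyl}-6-methoxyphenol, E/Z mixture at both alkenes | COc1ccc(C=Cc2ccc(O)cc2)c(Oc2ccccc2C=Cc2cc(Br)c(O)c(OC)c2)c1OC | intermediate
10 | 2-bromo-4-{2-[2-(6-[2-(4-hydroxyphenyl)ethyl]-2,3-dimethoxyphenoxy)phenyl]ethyl}-6-methoxyphenol | COc1ccc(CCc2ccc(O)cc2)c(Oc2ccccc2CCc2cc(Br)c(O)c(OC)c2)c1OC | intermediate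
11 | macrocyclic 4-methoxycyclohexa-2,5-dienone: ring A of 12 as its para-quinol methyl ether, racemic at the quaternary carbon (not isolated) | COC1=CC2(OC)C=C(C1=O)Oc1ccc(cc1)CCc1ccc(OC)c(OC)c1Oc1ccccc1CC2 | intermediate
12 | 17-membered macrocyclic bis(bibenzyl), tri-O-methyl ether of 13 (ring A 4-hydroxy-3-methoxy-5-aryloxy; ring C 3,4-dimethoxy-2-aryloxy) | COc1cc2cc(c1O)Oc1ccc(cc1)CCc1ccc(OC)c(OC)c1Oc1ccccc1CC2 | intermediate
13 | CNP0114693.0, macrocyclic bis(bibenzyl) tetraol (ring A 3,4-dihydroxy-5-aryloxy; ring B para-phenylene ether; ring C 3,4-dihydroxy-2-aryloxy; ring D ortho-phenylene ether); achiral | Oc1cc2cc(c1O)Oc1ccc(cc1)CCc1ccc(O)c(O)c1Oc1ccccc1CC2 | target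

**Count and risks**
Total steps: 6. Longest linear sequence: 6.

The three steps most likely to fail:

Step 5 (oxidative macrocyclisation). The ring B phenol carries no ortho halogens, so attack through its ortho carbon (C–C coupling) and methanol capture of the cation compete with the wanted O-attack, and the 17-membered ring is strained. Fallback: set out from 6 and close the ring by copper-catalysed etherification at the same C–Br carbon. O-methylation of 6 (MeI, K2CO3, acetone) gives 2-{2-[2-(3-bromo-4,5-dimethoxyphenyl)ethenyl]phenoxy}-3,4-dimethoxybenzaldehyde F1. Wittig reaction with ylide 8 gives 4-{2-[2-(2-[2-(3-bromo-4,5-dimethoxyphenyl)ethenyl]phenoxy)-3,4-dimethoxyphenyl]ethenyl}phenol F2. Diimide reduction gives 4-{2-[2-(2-[2-(3-bromo-4,5-dimethoxyphenyl)ethyl]phenoxy)-3,4-dimethoxyphenyl]ethyl}phenol F3. Intramolecular Ullmann coupling (CuI, N,N-dimethylglycine, Cs2CO3, dioxane, 100 °C, high dilution) gives the macrocyclic tetramethyl ether F4, and BBr3 then returns to the route at 13.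

Step 2 (SNAr). Fluoroarene 5 is deactivated by its two methoxy groups, and 4 offers two phenoxides. Fallback: set out from 5 and bring ring D in as a small single phenol that can be used in excess. SNAr with 2-hydroxybenzyl alcohol (Cs2CO3, DMSO) gives 2-[2-(hydroxymethyl)phenoxy]-3,4-dimethoxybenzaldehyde F5. Wittig reaction with ylide 8 gives 4-{2-[2-(2-(hydroxymethyl)phenoxy)-3,4-dimethoxyphenyl]ethenyl}phenol F6. PPh3·HBr (MeCN, reflux) gives {2-[6-(2-(4-hydroxyphenyl)ethenyl)-2,3-dimethoxyphenoxy]benzyl}triphenylphosphonium bromide F7, and its Wittig reaction with 1 returns to the route at 9.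

Step 1 (Wittig on a phenoxide aldehyde). Deprotonated 1 is a vinylogous carboxylate and a poor electrophile. Fallback: set out from 1 and move the ylide onto ring A. NaBH4 (MeOH) gives 2-bromo-4-(hydroxymethyl)-6-methoxyphenol F8. PPh3·HBr (MeCN, reflux) gives (3-bromo-4-hydroxy-5-methoxybenzyl)triphenylphosphonium bromide F9, and its Wittig reaction with salicylaldehyde (KOtBu, THF) returns to the route at 4.

**Further compounds**
F1 | step 5 | 2-{2-[2-(3-bromo-4,5-dimethoxyphenyl)ethenyl]phenoxy}-3,4-dimethoxybenzaldehyde | COc1ccc(C=O)c(Oc2ccccc2C=Cc2cc(Br)c(OC)c(OC)c2)c1OC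
F2 | step 5 | 4-{2-[2-(2-[2-(3-bromo-4,5-dimethoxyphenyl)ethenyl]phenoxy)-3,4-dimethoxyphenyl]ethenyl}phenol | COc1ccc(C=Cc2ccc(O)cc2)c(Oc2ccccc2C=Cc2cc(Br)c(OC)c(OC)c2)c1OC
F3 | step 5 | 4-{2-[2-(2-[2-(3-bromo-4,5-dimethoxyphenyl)ethyl]phenoxy)-3,4-dimethoxyphenyl]ethyl}phenol | COc1ccc(CCc2ccc(O)cc2)c(Oc2ccccc2CCc2cc(Br)c(OC)c(OC)c2)c1OC
F4 | step 5 | macrocyclic bis(bibenzyl) tetramethyl ether (tetra-O-methyl ether of 13) | COc1cc2cc(c1OC)Oc1ccc(cc1)CCc1ccc(OC)c(OC)c1Oc1ccccc1CC2
F5 | step 2 | 2-[2-(hydroxymethyl)phenoxy]-3,4-dimethoxybenzaldehyde | COc1ccc(C=O)c(Oc2ccccc2CO)c1OC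
F6 | step 2 | 4-{2-[2-(2-(hydroxymethyl)phenoxy)-3,4-dimethoxyphenyl]ethenyl}phenol | COc1ccc(C=Cc2ccc(O)cc2)c(Oc2ccccc2CO)c1OC
F7 | step 2 | {2-[6-(2-(4-hydroxyphenyl)ethenyl)-2,3-dimethoxyphenoxy]benzyl}triphenylphosphonium bromide | [Br-].COc1ccc(C=Cc2ccc(O)cc2)c(Oc2ccccc2C[P+](c2ccccc2)(c2ccccc2)c2ccccc2)c1OC
F8 | step 1 | 2-bromo-4-(hydroxymethyl)-6-methoxyphenol | COc1cc(CO)cc(Br)c1O
F9 | step 1 | (3-bromo-4-hydroxy-5-methoxybenzyl)triphenylphosphonium bromide | [Br-].COc1cc(C[P+](c2ccccc2)(c2ccccc2)c2ccccc2)cc(Br)c1O
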